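Amounts first: you charge as much Q as J, 0.18 M each, and Z can take 0.0540 M of the Q for good. Once it has, a run tends towards about 0.126 M of D and 0.0540 M of J. You have to choose which recipe to run again.

all flasks: Z 0.0540 M; time 25 s
- winter: Q 0.18 M (fed, over 20 s); J 0.180 M; all else is in the flask from the start; the feed brings no volume worth counting
- summer: Q 0.18 M; J 0.180 M; everything together at the start
- spring: Q 0.18 M; J 0.180 M (fed, over 20 s); all else is in the flask from the start; the feed brings no volume worth counting

    Q + J ⇌ L + D (K1 = 4.0, k1 = 28 L mol⁻¹ s⁻¹)
    L → X (k2 = 0.18 s⁻¹)
    J + L ⇌ J.L, settled at all times (K3 = 2.1 L mol⁻¹)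
    Q + Z → Q.Z (k4 = 16 L mol⁻¹ s⁻¹)

- L is meant together with its J.L
- run time (winter): 25 s

1. the best flask by amount of L, in percent of the Q charged; "all alike" if 1.5 percentage points covers them all (winter / summer / spring / all alike)
2. amount of L at the end, in percent of the Q charged, winter
3. amount of L at the end, in percent of the Q charged, summer
4. amount of L at the end, in percent of the Q charged, spring

Follow one molecule of Q. Becoming L does not doom it: the step back to Q is open. In summer Q's forward half-life with J is 0.14 s, far shorter than the 5.56 s that L lasts, so Q, L and J.L act as one pool (a pre-equilibrium) with a leak. Z's half-life on Q there is 0.80 s, so I take Z's share off at once, leaving 70.0% of the Q charged in the pool. The odds inside the pool, at the amounts above, are: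

[L]/[Q] = 4.0 × [J]/[D] = 1.71

[J.L]/[L] = 2.1 L mol⁻¹ × [J] = 0.113

The molecule leaks to X from free L, where it stands 58.9% of the time. L with J.L makes up 65.6% of the pool. So the pool's time constant is

5.56 s / 58.9% = 9.43 s

My reckoning for summer, whose pool stands from the start:

70.0% × 65.6% = 45.9% as L with J.L, and 45.9% × exp(−25 s / 9.43 s) = 3.24%

In winter Q arrives in portions, each later than the last, so for that flask I average the survival over the feed:

45.9% × (9.43 s / 20 s) × (exp(−5.00 s / 9.43 s) − exp(−25 s / 9.43 s)) = 11.2%

So I would feed Q as in winter, since that figure is larger than summer's. My reckoning stops there: spring feeds J into Q that stands from the start, and I have no line for that flask.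

The forecast reckons all three flasks. It picks winter, with 10% for winter, 7.7% for spring and 2.9% for summer, and its ground is: “Winter is best because its L is made latest.” My figures stand above its figures, for winter and for summer.

The flask that gives most is winter, with 9.89%, against 7.58% for spring and 2.72% for summer. With the dosing over 6.00 s, winter ends at 3.65%. Now use the time constant on spring, where Z is at 0% at 20.0 s. Q and L together stand at 19.4% of the Q charged, and 5.00 s at 9.43 s leaves 11.4%. The run shows 11.2%.

Now summer read at 6.0 s: the pool line gives 24.3% as L. The run shows 25.1%.

The constants used here are those of an exercise; the rest is arithmetic.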